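**Strategy.** Everything rests on the C8–C10 bond (numbering: furan ring C1–C4, chain C5–C20, branch methyls C9, C14, C19, tetronic acid ring C21–C24): it links the methyl-bearing sp2 carbon of the 7E olefin to a methylene lying homoallylic to the 12Z olefin. A carboxyl group on C10 is the traceless handle. In one operation, nickel-electrocatalytic decarboxylative alkenylation joins the redox-active ester of a (Z)-4-enoic acid, which already carries the 18S centre and the O-methylated 20Z-ylidene tetronate ring, to an (E)-2-iodo-2-alkene bearing the 3-furyl ring. Both olefin geometries are set beforehand and retained; only O-demethylation follows.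

Key step: step 14

Assumption and convention: the silylethyl acetate ester used in step 7 is treated as purchasable (otherwise one acetylation from its parent alcohol); locants in steps 7–13 are those of the dec-4-enoate names, while C8, C10, C12, C13 and C18 in steps 14 and 15 follow the overview numbering.

**Fragment A: alkenyl iodide**

Step 1
Reactants: 1 pent-3-yn-1-ol
Product: 2 5-iodopent-2-yne
Conditions: I2, PPh3, imidazole, CH2Cl2, 0 °C to rt
Reagents that add atoms: iodine, [I][I]
Why: Appel-type iodination: the alkoxyphosphonium ion formed from PPh3/I2 is displaced by iodide in an SN2 step that leaves the internal alkyne untouched.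

Step 2
Reactants: 2 5-iodopent-2-yne; 3 3-bromofuran
Product: 5 3-(pent-3-yn-1-yl)furan, via pent-3-yn-1-ylzinc iodide 4 (not isolated)
Conditions: Zn dust (activated with BrCH2CH2Br and Me3SiCl), DMA, 40 °C; then 3, Pd(OAc)2 (2 mol%), SPhos (4 mol%), THF/DMA, rt to 50 °C
Reagents that add atoms: none
Why: Zinc inserts into the primary C–I bond to give an alkylzinc iodide that tolerates the internal alkyne, and Negishi coupling under zerovalent palladium/SPhos catalysis joins it to C3 of the furan.

Step 3
Reactants: 5 3-(pent-3-yn-1-yl)furan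
Product: 7 3-[(3E)-4-iodopent-3-en-1-yl]furan, via alkenylzirconocene chloride 6 (not isolated)
Conditions: Cp2Zr(H)Cl (2.5 equiv), THF, 50 °C; then I2, THF, 0 °C
Reagents that add atoms: iodine, [I][I]
Why: syn-Hydrozirconation of the 2-alkyne, run with excess Cp2Zr(H)Cl at 50 °C so that the regioisomers equilibrate to zirconium on the less hindered methyl-bearing carbon, followed by iodinolysis with retention, should give the E iodide (H and I cis).

**Fragment B: methyl tetronate**

Step 4
Reactants: 8 ethyl 2-methyl-3-oxobutanoate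
Product: 10 4-hydroxy-3-methylfuran-2(5H)-one (3-methyltetronic acid), via ethyl 4-bromo-2-methyl-3-oxobutanoate 9 (not isolated)
Conditions: Br2, CHCl3, 0 °C to rt, 16 h; then neat, 110 °C
Reagents that add atoms: none
Why: Classical tetronic acid synthesis: bromination and HBr-mediated equilibration place bromine on C4, and on heating the ester carbonyl oxygen displaces it (5-exo-tet) with loss of bromoethane to close the lactone.

Step 5
Reactants: 10 4-hydroxy-3-methylfuran-2(5H)-one
Product: 11 4-methoxy-3-methylfuran-2(5H)-one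
Conditions: Me2SO4, K2CO3, acetone, reflux
Reagents that add atoms: dimethyl sulfate, COS(=O)(=O)OC
Why: O-Methylation of the vinylogous acid gives the methyl tetronate, which masks the acidic OH and allows later lithiation at C5.

**Main line**

Step 6
Reactants: 12 nerol, (2Z)-3,7-dimethylocta-2,6-dien-1-ol
Product: 13 neryl bromide, (2Z)-1-bromo-3,7-dimethylocta-2,6-diene
Conditions: PBr3 (0.4 equiv), Et2O, −10 °C; used crude
Reagents that add atoms: phosphorus tribromide, BrP(Br)Br
Why: SN2 bromination of the primary allylic alcohol at low temperature should proceed without allylic transposition and with retention of the 2Z geometry.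

Step 7
Reactants: 13 neryl bromide; 14 2-(trimethylsilyl)ethyl acetate
Product: 16 2-(trimethylsilyl)ethyl (4Z)-5,9-dimethyldeca-4,8-dienoate, via lithium enolate of the acetate 15 (not isolated)
Conditions: 14, LiN(iPr)2, THF, −78 °C; then 13, DMPU, −78 to −30 °C
Reagents that add atoms: none
Why: Ester enolate alkylation: the lithium enolate attacks the primary allylic bromide in SN2 fashion, adding the two carbons that become the radical-bearing methylene and its carboxyl handle while the Z olefin is preserved.

Step 8
Reactants: 16 2-(trimethylsilyl)ethyl (4Z)-5,9-dimethyldeca-4,8-dienoate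
Product: 17 2-(trimethylsilyl)ethyl (4Z,8E)-10-hydroxy-5,9-dimethyldeca-4,8-dienoate
Conditions: SeO2 (0.3 equiv), t-BuOOH (3 equiv), salicylic acid (0.1 equiv), CH2Cl2, rt
Reagents that add atoms: selenium dioxide, O=[Se]=O; tert-butyl hydroperoxide, CC(C)(C)OO
Why: SeO2-catalysed allylic oxidation (ene reaction then 2,3-sigmatropic shift) with t-BuOOH as terminal oxidant is selective for the E methyl group of the terminal trisubstituted olefin over the more hindered internal one.

Step 9
Reactants: 17 2-(trimethylsilyl)ethyl (4Z,8E)-10-hydroxy-5,9-dimethyldeca-4,8-dienoate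
Product: 18 2-(trimethylsilyl)ethyl (4Z,9S)-10-hydroxy-5,9-dimethyldec-4-enoate
Conditions: Ru(OAc)2[(S)-BINAP] (1 mol%), H2 (100 atm), MeOH, 25 °C
Reagents that add atoms: none
Why: Hydroxyl-directed Noyori-type asymmetric hydrogenation: the Ru–BINAP dicarboxylate reduces only the allylic C8=C9 bond (isolated C4=C5 olefin and ester untouched), and by the facial model established for geraniol and nerol the (S)-BINAP complex should deliver H2 to the face that gives the 9S centre.

Step 10
Reactants: 18 2-(trimethylsilyl)ethyl (4Z,9S)-10-hydroxy-5,9-dimethyldec-4-enoate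
Product: 19 2-(trimethylsilyl)ethyl (4Z,9S)-5,9-dimethyl-10-oxodec-4-enoate
Conditions: Dess–Martin periodinane, CH2Cl2, 0 °C to rt; used at once
Reagents that add atoms: none
Why: Dess–Martin oxidation under near-neutral conditions should give the α-branched aldehyde without epimerisation, provided it is carried on immediately.

Step 11
Reactants: 19 2-(trimethylsilyl)ethyl (4Z,9S)-5,9-dimethyl-10-oxodec-4-enoate; 11 4-methoxy-3-methylfuran-2(5H)-one
Product: 21 2-(trimethylsilyl)ethyl (4Z,9S)-10-hydroxy-10-(3-methoxy-4-methyl-5-oxo-2,5-dihydrofuran-2-yl)-5,9-dimethyldec-4-enoate as a mixture of epimers at the two new centres, via lithium 4-methoxy-3-methylfuran-2-olate 20 (not isolated)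
Conditions: 11, LiN(iPr)2, THF, −78 °C; then 19, −78 °C; NH4Cl (aq)
Reagents that add atoms: none
Why: Aldol addition: deprotonation of 11 at C5 gives the aromatic lithium furanolate, which adds through C5 to the aldehyde at −78 °C faster than it enolises it; the two new centres form unselectively and are both removed in step 12.

Step 12
Reactants: 21 aldol adduct
Product: 23 2-(trimethylsilyl)ethyl (4Z,9S,10Z)-10-(3-methoxy-4-methyl-5-oxofuran-2(5H)-ylidene)-5,9-dimethyldec-4-enoate, via C10 mesylate 22 (not isolated)
Conditions: MsCl, Et3N, CH2Cl2, 0 °C; then DBU, 0 °C to rt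
Reagents that add atoms: none
Why: Mesylation then DBU-mediated E1cB elimination through the furanolate gives the conjugated 5-ylidene butenolide, the Z isomer (C9 chain syn to the ring oxygen, away from the 4-methoxy group) being thermodynamically preferred, and brief exposure at low temperature should leave the now vinylogously acidic 9S centre intact.

Step 13
Reactants: 23 ylidene silylethyl ester
Product: 24 (4Z,9S,10Z)-10-(3-methoxy-4-methyl-5-oxofuran-2(5H)-ylidene)-5,9-dimethyldec-4-enoic acid
Conditions: Bu4NF, AcOH (1:1), THF, 0 °C to rt; pH 4 buffer work-up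
Reagents that add atoms: none
Why: Fluoride attack on silicon triggers β-elimination (ethylene and Me3SiF) and frees the carboxylic acid, while the acetic acid buffer keeps the medium too weakly basic to deprotonate C9–H, which is vinylogously activated by the lactone.

Step 14
Reactants: 24 (4Z,9S,10Z)-10-(3-methoxy-4-methyl-5-oxofuran-2(5H)-ylidene)-5,9-dimethyldec-4-enoic acid; 7 3-[(3E)-4-iodopent-3-en-1-yl]furan
Product: 26 (5Z)-5-[(2S,6Z,10E)-13-(furan-3-yl)-2,6,10-trimethyltrideca-6,10-dien-1-ylidene]-4-methoxy-3-methylfuran-2(5H)-one, via N-hydroxyphthalimide ester 25 (not isolated)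
Conditions: N-hydroxyphthalimide, iPrN=C=NiPr, DMF, rt; then 7 (1.5 equiv), NiCl2·6H2O (20 mol%), 2,2'-bipyridine (20 mol%), AgNO3 (30 mol%), LiCl, DMF, Mg anode, reticulated vitreous carbon cathode, constant current, rt
Reagents that add atoms: none
Why: The N-hydroxyphthalimide ester 25 accepts an electron (at the silver-nanoparticle-coated cathode or from low-valent nickel) and fragments to CO2, phthalimide anion and the primary C10 radical, while zerovalent nickel–bipyridine inserts into the C–I bond of 7; radical capture by the alkenylnickel species and reductive elimination from trivalent nickel forge the C10–C8 bond, the Mg anode supplying the electrons. The closest known reaction type is the nickel-electrocatalytic decarboxylative alkenylation of redox-active esters with alkenyl halides, developed for this kind of 1,5-diene assembly in polyprenoids. No ring is closed and no stereocentre is created. The step needs retention of both olefin geometries: the 7E geometry is carried through stereoretentive oxidative addition and reductive elimination at sp2 carbon, and the 12Z geometry survives if nickel capture of the C10 homoallyl radical outruns its reversible 3-exo closure onto C12=C13. It also needs chemoselectivity, which the mild cathode potential (O-methyl tetronate and furan are not reduced) and the absence of competing acidic or electrophilic sites should secure.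

Step 15
Reactants: 26 O-methyl tetronate
Product: 27 (5Z)-5-[(2S,6Z,10E)-13-(furan-3-yl)-2,6,10-trimethyltrideca-6,10-dien-1-ylidene]-4-hydroxy-3-methylfuran-2(5H)-one (target, CNP0168546.4)
Conditions: NaSEt, DMF, rt to 50 °C; then aq. HCl to pH 3
Reagents that add atoms: none
Why: SN2 O-demethylation: ethanethiolate attacks the methyl group of the vinylogous methyl ester and releases the tetronate anion, which on acidification gives the tetronic acid; olefins, furan and the 18S centre should not be affected.

**Compound list**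

1 | pent-3-yn-1-ol | CC#CCCO | starting material
2 | 5-iodopent-2-yne | CC#CCCI | intermediate
3 | 3-bromofuran | Brc1ccoc1 | starting material
4 | pent-3-yn-1-ylzinc iodide | CC#CCC[Zn]I | intermediate (not isolated)
5 | 3-(pent-3-yn-1-yl)furan | CC#CCCc1ccoc1 | intermediate
6 | chlorobis(cyclopentadienyl)[(E)-5-(furan-3-yl)pent-2-en-2-yl]zirconium (rings drawn sigma-bonded) | C/C(=C\CCc1ccoc1)[Zr](Cl)(C1C=CC=C1)C1C=CC=C1 | intermediate (not isolated)
7 | 3-[(3E)-4-iodopent-3-en-1-yl]furan | C/C(I)=C\CCc1ccoc1 | intermediate
8 | ethyl 2-methyl-3-oxobutanoate | CCOC(=O)C(C)C(C)=O | starting material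
9 | ethyl 4-bromo-2-methyl-3-oxobutanoate | CCOC(=O)C(C)C(=O)CBr | intermediate (not isolated)
10 | 4-hydroxy-3-methylfuran-2(5H)-one | CC1=C(O)COC1=O | intermediate
11 | 4-methoxy-3-methylfuran-2(5H)-one | COC1=C(C)C(=O)OC1 | intermediate
12 | nerol | CC(C)=CCC/C(C)=C\CO | starting material
13 | neryl bromide | CC(C)=CCC/C(C)=C\CBr | intermediate
14 | 2-(trimethylsilyl)ethyl acetate | CC(=O)OCC[Si](C)(C)C | starting material
15 | lithium enolate of 14 | C=C(O[Li])OCC[Si](C)(C)C | intermediate (not isolated)
16 | 2-(trimethylsilyl)ethyl (4Z)-5,9-dimethyldeca-4,8-dienoate | CC(C)=CCC/C(C)=C\CCC(=O)OCC[Si](C)(C)C | intermediate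
17 | 2-(trimethylsilyl)ethyl (4Z,8E)-10-hydroxy-5,9-dimethyldeca-4,8-dienoate | OC/C(C)=C/CC/C(C)=C\CCC(=O)OCC[Si](C)(C)C | intermediate
18 | 2-(trimethylsilyl)ethyl (4Z,9S)-10-hydroxy-5,9-dimethyldec-4-enoate | OC[C@@H](C)CCC/C(C)=C\CCC(=O)OCC[Si](C)(C)C | intermediate
19 | 2-(trimethylsilyl)ethyl (4Z,9S)-5,9-dimethyl-10-oxodec-4-enoate | O=C[C@@H](C)CCC/C(C)=C\CCC(=O)OCC[Si](C)(C)C | intermediate
20 | lithium 4-methoxy-3-methylfuran-2-olate | COc1coc(O[Li])c1C | intermediate (not isolated)
21 | 2-(trimethylsilyl)ethyl (4Z,9S)-10-hydroxy-10-(3-methoxy-4-methyl-5-oxo-2,5-dihydrofuran-2-yl)-5,9-dimethyldec-4-enoate (epimer mixture at C10 and the ring carbon) | COC1=C(C)C(=O)OC1C(O)[C@@H](C)CCC/C(C)=C\CCC(=O)OCC[Si](C)(C)C | intermediate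
22 | C10 methanesulfonate of 21 | COC1=C(C)C(=O)OC1C(OS(C)(=O)=O)[C@@H](C)CCC/C(C)=C\CCC(=O)OCC[Si](C)(C)C | intermediate (not isolated)
23 | 2-(trimethylsilyl)ethyl (4Z,9S,10Z)-10-(3-methoxy-4-methyl-5-oxofuran-2(5H)-ylidene)-5,9-dimethyldec-4-enoate | CC1=C(OC)/C(=C/[C@@H](C)CCC/C(C)=C\CCC(=O)OCC[Si](C)(C)C)OC1=O | intermediate
24 | (4Z,9S,10Z)-10-(3-methoxy-4-methyl-5-oxofuran-2(5H)-ylidene)-5,9-dimethyldec-4-enoic acid | CC1=C(OC)/C(=C/[C@@H](C)CCC/C(C)=C\CCC(=O)O)OC1=O | intermediate
25 | 1,3-dioxoisoindolin-2-yl ester of 24 | CC1=C(OC)/C(=C/[C@@H](C)CCC/C(C)=C\CCC(=O)ON2C(=O)c3ccccc3C2=O)OC1=O | intermediate (not isolated)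
26 | (5Z)-5-[(2S,6Z,10E)-13-(furan-3-yl)-2,6,10-trimethyltrideca-6,10-dien-1-ylidene]-4-methoxy-3-methylfuran-2(5H)-one | CC1=C(OC)/C(=C/[C@@H](C)CCC/C(C)=C\CC/C(C)=C/CCc2ccoc2)OC1=O | intermediate
27 | (5Z)-5-[(2S,6Z,10E)-13-(furan-3-yl)-2,6,10-trimethyltrideca-6,10-dien-1-ylidene]-4-hydroxy-3-methylfuran-2(5H)-one | CC1=C(O)/C(=C/[C@@H](C)CCC/C(C)=C\CC/C(C)=C/CCc2ccoc2)OC1=O | target

**Totals**

Total steps: 15 (steps 1–3 give iodide 7, steps 4–5 give tetronate 11, steps 6–15 are the main line).
Longest linear sequence: 10 steps (nerol 12 to target 27, steps 6–15).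

**Steps most likely to fail**

1. Step 14 (key coupling). The activated ester may be consumed by unproductive reduction (hydrodecarboxylation, radical dimerisation) before nickel capture. The homoallyl radical may also close reversibly to a cyclopropylcarbinyl radical and so erode the 12Z geometry, and oxidative addition of the α-methyl-substituted iodide may be slow. Fallback (a redox-neutral coupling with a preformed alkenyl nucleophile instead of a cathodic cross-electrophile coupling): setting out from 24 and 7, acid 24 is converted into the N-hydroxyphthalimide ester 25, this time isolated (N-hydroxyphthalimide, iPrN=C=NiPr, DMAP cat., CH2Cl2). Iodide 7 is converted by iodine–lithium exchange (t-BuLi, Et2O, −78 °C) into (Z)-[5-(furan-3-yl)pent-2-en-2-yl]lithium F1 and then with ZnCl2 into (E)-[5-(furan-3-yl)pent-2-en-2-yl]zinc chloride F2. Decarboxylative Negishi-type alkenylation of 25 with F2 (Ni(acac)2, 2,2'-bipyridine, THF/DMF, rt) should return the route at 26; the higher standing concentration of alkenylnickel should favour fast radical capture.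

2. Step 9 (asymmetric hydrogenation). Facial selectivity in hydrogen delivery to the 2-methyl-substituted allylic alcohol may be insufficient or opposite to the geraniol model, and olefin migration may precede reduction. Fallback (carboxylate-directed instead of hydroxyl-directed hydrogenation, on the tiglic acid substrate class whose induction is well established): setting out from 17, MnO2 (CH2Cl2) should give 2-(trimethylsilyl)ethyl (4Z,8E)-5,9-dimethyl-10-oxodeca-4,8-dienoate F3. Pinnick oxidation (NaClO2, NaH2PO4, 2-methylbut-2-ene, t-BuOH/H2O) should give (2E,6Z)-2,6-dimethyl-10-oxo-10-[2-(trimethylsilyl)ethoxy]deca-2,6-dienoic acid F4. Hydrogenation with the Ru(OAc)2(BINAP) enantiomer that gives (S)-2-methylbutanoic acid from tiglic acid (H2, MeOH) should give (2S,6Z)-2,6-dimethyl-10-oxo-10-[2-(trimethylsilyl)ethoxy]dec-6-enoic acid F5. Activation as the isobutyl carbonic mixed anhydride F6 (i-BuOCOCl, N-methylmorpholine, THF, −15 °C) and NaBH4 reduction should return the route at 18.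

3. Step 13 (ester cleavage beside the ylidene tetronate). Fluoride may deprotonate C9, causing epimerisation or ylidene isomerisation, or cleavage may stall under the buffered conditions. Fallback (the order of events is reversed so that no ester has to be removed in the presence of the tetronate): setting out from 18, saponification (LiOH, THF/MeOH/H2O) should give (4Z,9S)-10-hydroxy-5,9-dimethyldec-4-enoic acid F7. Activation in situ (N-hydroxyphthalimide, iPrN=C=NiPr, DMF, no DMAP) to 1,3-dioxoisoindolin-2-yl (4Z,9S)-10-hydroxy-5,9-dimethyldec-4-enoate F8, followed by the nickel-electrocatalytic coupling of step 14 with 7, should give (2S,6Z,10E)-13-(furan-3-yl)-2,6,10-trimethyltrideca-6,10-dien-1-ol F9. Dess–Martin oxidation should give (2S,6Z,10E)-13-(furan-3-yl)-2,6,10-trimethyltrideca-6,10-dienal F10, and aldol addition of furanolate 20 (from 11) should give the aldol adduct 5-[(2S,6Z,10E)-13-(furan-3-yl)-1-hydroxy-2,6,10-trimethyltrideca-6,10-dien-1-yl]-4-methoxy-3-methylfuran-2(5H)-one F11. Mesylation to its methanesulfonate F12 and DBU elimination should return the route at 26.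

**Further compounds**

F1 | step 14 | (Z)-[5-(furan-3-yl)pent-2-en-2-yl]lithium | [Li]/C(C)=C/CCc1ccoc1
F2 | step 14 | (E)-[5-(furan-3-yl)pent-2-en-2-yl]zinc chloride | Cl[Zn]/C(C)=C/CCc1ccoc1
F3 | step 9 | 2-(trimethylsilyl)ethyl (4Z,8E)-5,9-dimethyl-10-oxodeca-4,8-dienoate | O=C/C(C)=C/CC/C(C)=C\CCC(=O)OCC[Si](C)(C)C
F4 | step 9 | (2E,6Z)-2,6-dimethyl-10-oxo-10-[2-(trimethylsilyl)ethoxy]deca-2,6-dienoic acid | OC(=O)/C(C)=C/CC/C(C)=C\CCC(=O)OCC[Si](C)(C)C
F5 | step 9 | (2S,6Z)-2,6-dimethyl-10-oxo-10-[2-(trimethylsilyl)ethoxy]dec-6-enoic acid | OC(=O)[C@@H](C)CCC/C(C)=C\CCC(=O)OCC[Si](C)(C)C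
F6 | step 9 | isobutyl carbonic mixed anhydride of F5 | CC(C)COC(=O)OC(=O)[C@@H](C)CCC/C(C)=C\CCC(=O)OCC[Si](C)(C)C
F7 | step 13 | (4Z,9S)-10-hydroxy-5,9-dimethyldec-4-enoic acid | OC[C@@H](C)CCC/C(C)=C\CCC(=O)O
F8 | step 13 | 1,3-dioxoisoindolin-2-yl (4Z,9S)-10-hydroxy-5,9-dimethyldec-4-enoate | OC[C@@H](C)CCC/C(C)=C\CCC(=O)ON1C(=O)c2ccccc2C1=O
F9 | step 13 | (2S,6Z,10E)-13-(furan-3-yl)-2,6,10-trimethyltrideca-6,10-dien-1-ol | OC[C@@H](C)CCC/C(C)=C\CC/C(C)=C/CCc1ccoc1
F10 | step 13 | (2S,6Z,10E)-13-(furan-3-yl)-2,6,10-trimethyltrideca-6,10-dienal | O=C[C@@H](C)CCC/C(C)=C\CC/C(C)=C/CCc1ccoc1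
F11 | step 13 | 5-[(2S,6Z,10E)-13-(furan-3-yl)-1-hydroxy-2,6,10-trimethyltrideca-6,10-dien-1-yl]-4-methoxy-3-methylfuran-2(5H)-one | COC1=C(C)C(=O)OC1C(O)[C@@H](C)CCC/C(C)=C\CC/C(C)=C/CCc1ccoc1
F12 | step 13 | methanesulfonate of F11 | COC1=C(C)C(=O)OC1C(OS(C)(=O)=O)[C@@H](C)CCC/C(C)=C\CC/C(C)=C/CCc1ccoc1
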